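The route rests on disconnecting the C8'–C9' bond of the spiro-dihydrofuran (the CH bearing the 4-hydroxyphenyl group to the spiro carbon, which is also C2 of the benzofuranone). The feature exploited is that the spiro carbon, attached to C8 of the afzelechin A ring, lies 1,5 to the benzylic CH2 of an ether on the neighbouring O7. The precursor is therefore a 2-hydroxy-2-arylbenzofuranone hemiketal in which all flavan phenols carry 4-(benzyloxy)benzyl groups. Acid ionisation, 1,5-hydride shift from the O7 ether and enol/oxocarbenium closure under a chiral Brønsted acid should form the bond, the ring and both stereocentres in one operation, turning a protecting group into skeleton.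

Key step: step 6

Assumption: the chiral-pool flavan-3-ol of step 1 and the phenol of step 4 are taken as purchasable; BOB stands for 4-(benzyloxy)benzyl; primed locants in the spiro compounds are those of the furo[2,3-h]chromene half (O7', C8', spiro C9' = benzofuranone C2); the chiral acid of step 6 is defined as the enantiomer that gives the (S) spiro centre.

Step 1
Reactants: 1 (+)-afzelechin; 2 4-(benzyloxy)benzyl chloride
Product: 3 5,7,4'-tri-O-BOB-afzelechin
Conditions: K2CO3, Bu4NI (cat.), DMF, rt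
Reagents that add atoms: 4-(benzyloxy)benzyl chloride, ClCc1ccc(OCc2ccccc2)cc1
Why: Williamson etherification in which carbonate deprotonates only the three phenols (not the secondary 3-OH), leaving both stereocentres untouched and placing on O7 the benzylic CH2 that later becomes C8'.

Step 2
Reactants: 3 5,7,4'-tri-O-BOB-afzelechin; 4 N-bromosuccinimide
Product: 5 8-bromo-5,7,4'-tri-O-BOB-afzelechin
Conditions: NBS, CH2Cl2, −78 °C → rt
Reagents that add atoms: N-bromosuccinimide, O=C1CCC(=O)N1Br
Why: Electrophilic aromatic bromination with the C8 selectivity known for 5,7-di-O-benzylated flavan-3-ols, the position between O7 and the pyran oxygen being the more nucleophilic one.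

Step 3
Reactants: 5 8-bromo-5,7,4'-tri-O-BOB-afzelechin; 6 benzyl bromide
Product: 7 3-O-benzyl-8-bromo-5,7,4'-tri-O-BOB-afzelechin
Conditions: NaH, BnBr, DMF, 0 °C → rt
Reagents that add atoms: benzyl bromide, BrCc1ccccc1
Why: Williamson etherification of the secondary alkoxide masks the only acidic proton before the organolithium step with a group that leaves in the final hydrogenolysis.

Step 4
Reactants: 8 3,5-bis(benzyloxy)phenol; 9 oxalyl chloride
Product: 11 4,6-bis(benzyloxy)benzofuran-2,3-dione, via aryl chlorooxoacetate 10 (not isolated)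
Conditions: (COCl)2, Et2O, 0 °C → reflux
Reagents that add atoms: oxalyl chloride, O=C(Cl)C(Cl)=O
Why: O-acylation of the phenol gives aryl chlorooxoacetate 10, which closes by intramolecular Friedel–Crafts acylation at the ortho carbon activated by the para benzyloxy group to the cyclic α-keto lactone.

Step 5
Reactants: 7 3-O-benzyl-8-bromo-5,7,4'-tri-O-BOB-afzelechin; 11 4,6-bis(benzyloxy)benzofuran-2,3-dione
Product: 13 4,6-bis(benzyloxy)-2-hydroxy-2-(3-O-benzyl-5,7,4'-tri-O-BOB-afzelechin-8-yl)benzofuran-3(2H)-one, via aryllithium 12 (not isolated)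
Conditions: n-BuLi, THF, −78 °C; cannulated into 11, THF, −78 °C; AcOH
Reagents that add atoms: none
Why: Bromine–lithium exchange and 1,2-addition of aryllithium 12 to the lactone carbonyl (an activated aryl ester, whereas the ketone is a vinylogous carbonate shielded by the peri benzyloxy group) give the hemiketal directly, at the 1,2-diketone oxidation level with a free ortho phenol; both hemiketal epimers form, which does not matter because that carbon becomes planar in step 6.

Step 6
Reactants: 13 4,6-bis(benzyloxy)-2-hydroxy-2-(3-O-benzyl-5,7,4'-tri-O-BOB-afzelechin-8-yl)benzofuran-3(2H)-one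
Product: 16 (2S,2'R,3'S,8'S)-3',4,6-tris(benzyloxy)-5'-(BOB-oxy)-2'-[4-(BOB-oxy)phenyl]-8'-[4-(benzyloxy)phenyl]-3',4'-dihydro-2'H,8'H-spiro[benzofuran-2,9'-furo[2,3-h]chromen]-3-one, via benzofuranylium ion 14 (not isolated), via oxocarbenium ion 15 (not isolated)
Conditions: 3,3'-bis(2,4,6-triisopropylphenyl)-1,1'-binaphthalene-2,2'-diyl N-triflylphosphoramide (10 mol%, the enantiomer that gives (2S)-16), 5 Å molecular sieves, CH2Cl2, −40 → 0 °C
Reagents that add atoms: none
Why: Proposed new method: the chiral acid ionises both epimers of hemiketal 13 (loss of water) to the same 3-oxobenzofuran-2-ylium ion 14, whose cationic carbon sits on flavan C8 and therefore 1,5 to the benzylic CH2 of the O7 ether; a [1,5]-hydride shift through a six-membered array gives the 4-alkoxyphenyl-stabilised oxocarbenium ion 15 and a now C–H acidic benzofuranone, whose enol adds to the oxocarbenium carbon to forge the C9'–C8' bond. The closest known reaction types are the acid-triggered internal redox cascades of benzylic ethers (1,5-hydride transfer, then ring closure, also under chiral phosphoric acids) and the acid-mediated 1,3 O-to-C ring contraction of cyclic enol acetals (Petasis–Ferrier type), which joins the same kind of enol/oxocarbenium pair into a 3-acyl oxolane. The dihydrofuran ring closes 5-endo-trig on the O7'=C8' oxocarbenium, the mode those ring contractions follow. Both new stereocentres are created in this closure between two planar partners: the spiro centre C9' by the chiral phosphoramidate, which hydrogen-bonds the enol OH and ion-pairs the oxocarbenium so that one enol face is attacked (the flavan centres are too remote to interfere), and C8' by the substrate, the aryl group taking the side of the benzofuranone ring oxygen rather than that of the C3 oxygen and its peri benzyloxy group, hence cis to O1 and trans to C=O. The step needs one hydride donor out of many benzylic C–H bonds and kinetic closure before ether acidolysis: only the O7 methylene can reach the cation (flavan C2–H, though also 1,5, is held anti by the pyran ring; the other ethers are remote), and the catalytic acid, sieves and low temperature should keep the BOB ethers intact and the closure irreversible.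

Step 7
Reactants: 16 protected spiro compound
Product: 17 (2S,2'R,3'S,8'S)-3',4,5',6-tetrahydroxy-2',8'-bis(4-hydroxyphenyl)-3',4'-dihydro-2'H,8'H-spiro[benzofuran-2,9'-furo[2,3-h]chromen]-3-one (CNP0228515.1)
Conditions: H2 (1 atm), Pd(OH)2/C, THF/MeOH, rt
Reagents that add atoms: none
Why: Hydrogenolysis of all benzylic ether protecting groups (the BOB groups leave as toluene and 4-methylphenol), while the two ring benzylic C–O bonds, secondary or neopentylic and embedded in rings, should survive as they do in debenzylation of flavan-3-ols; no stereocentre is touched.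

Compound list

1 | (+)-afzelechin, (2R,3S)-2-(4-hydroxyphenyl)chromane-3,5,7-triol | Oc1cc(O)c2c(c1)O[C@H](c1ccc(O)cc1)[C@@H](O)C2 | starting material
2 | 4-(benzyloxy)benzyl chloride | ClCc1ccc(OCc2ccccc2)cc1 | starting material
3 | (2R,3S)-5,7-bis{[4-(benzyloxy)benzyl]oxy}-2-(4-{[4-(benzyloxy)benzyl]oxy}phenyl)chroman-3-ol | O(Cc1ccc(OCc2ccccc2)cc1)c1cc(OCc2ccc(OCc3ccccc3)cc2)c2c(c1)O[C@H](c1ccc(OCc3ccc(OCc4ccccc4)cc3)cc1)[C@@H](O)C2 | intermediate
4 | N-bromosuccinimide | O=C1CCC(=O)N1Br | starting material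
5 | (2R,3S)-8-bromo-5,7-bis{[4-(benzyloxy)benzyl]oxy}-2-(4-{[4-(benzyloxy)benzyl]oxy}phenyl)chroman-3-ol | O(Cc1ccc(OCc2ccccc2)cc1)c1cc(OCc2ccc(OCc3ccccc3)cc2)c2c(c1Br)O[C@H](c1ccc(OCc3ccc(OCc4ccccc4)cc3)cc1)[C@@H](O)C2 | intermediate
6 | benzyl bromide | BrCc1ccccc1 | starting material
7 | (2R,3S)-3-(benzyloxy)-8-bromo-5,7-bis{[4-(benzyloxy)benzyl]oxy}-2-(4-{[4-(benzyloxy)benzyl]oxy}phenyl)chromane | O(Cc1ccc(OCc2ccccc2)cc1)c1cc(OCc2ccc(OCc3ccccc3)cc2)c2c(c1Br)O[C@H](c1ccc(OCc3ccc(OCc4ccccc4)cc3)cc1)[C@@H](OCc1ccccc1)C2 | intermediate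
8 | 3,5-bis(benzyloxy)phenol | Oc1cc(OCc2ccccc2)cc(OCc2ccccc2)c1 | starting material
9 | oxalyl chloride | O=C(Cl)C(Cl)=O | starting material
10 | 3,5-bis(benzyloxy)phenyl chlorooxoacetate | O=C(Cl)C(=O)Oc1cc(OCc2ccccc2)cc(OCc2ccccc2)c1 | intermediate (not isolated)
11 | 4,6-bis(benzyloxy)benzofuran-2,3-dione | O=C1Oc2cc(OCc3ccccc3)cc(OCc3ccccc3)c2C1=O | intermediate
12 | 8-lithio derivative of 7 (aryllithium) | O(Cc1ccc(OCc2ccccc2)cc1)c1cc(OCc2ccc(OCc3ccccc3)cc2)c2c(c1[Li])O[C@H](c1ccc(OCc3ccc(OCc4ccccc4)cc3)cc1)[C@@H](OCc1ccccc1)C2 | intermediate (not isolated)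
13 | 4,6-bis(benzyloxy)-2-hydroxy-2-[(2R,3S)-3-(benzyloxy)-5,7-bis{[4-(benzyloxy)benzyl]oxy}-2-(4-{[4-(benzyloxy)benzyl]oxy}phenyl)chroman-8-yl]benzofuran-3(2H)-one (both hemiketal epimers, in equilibrium with the open-chain 2-hydroxyaryl 1,2-diketone) | O=C1c2c(OCc3ccccc3)cc(OCc3ccccc3)cc2OC1(O)c1c(cc(OCc2ccc(OCc3ccccc3)cc2)c2c1O[C@H](c1ccc(OCc3ccc(OCc4ccccc4)cc3)cc1)[C@@H](OCc1ccccc1)C2)OCc1ccc(OCc2ccccc2)cc1 | intermediate
14 | 2-aryl-4,6-bis(benzyloxy)-3-oxobenzofuran-2-ylium ion (aryl = the flavan-8-yl group of 13), as its phosphoramidate ion pair | O=C1c2c(OCc3ccccc3)cc(OCc3ccccc3)cc2O[C+]1c1c(cc(OCc2ccc(OCc3ccccc3)cc2)c2c1O[C@H](c1ccc(OCc3ccc(OCc4ccccc4)cc3)cc1)[C@@H](OCc1ccccc1)C2)OCc1ccc(OCc2ccccc2)cc1 | intermediate (not isolated)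
15 | O7-[4-(benzyloxy)benzylidene]oxonium ion of the 2-aryl-4,6-bis(benzyloxy)benzofuran-3(2H)-one, as its phosphoramidate ion pair | O=C1c2c(OCc3ccccc3)cc(OCc3ccccc3)cc2OC1c1c(cc(OCc2ccc(OCc3ccccc3)cc2)c2c1O[C@H](c1ccc(OCc3ccc(OCc4ccccc4)cc3)cc1)[C@@H](OCc1ccccc1)C2)[O+]=Cc1ccc(OCc2ccccc2)cc1 | intermediate (not isolated)
16 | (2S,2'R,3'S,8'S)-3',4,6-tris(benzyloxy)-5'-{[4-(benzyloxy)benzyl]oxy}-2'-(4-{[4-(benzyloxy)benzyl]oxy}phenyl)-8'-[4-(benzyloxy)phenyl]-3',4'-dihydro-2'H,8'H-spiro[benzofuran-2,9'-furo[2,3-h]chromen]-3-one | O=C1c2c(OCc3ccccc3)cc(OCc3ccccc3)cc2O[C@]12c1c(cc(OCc3ccc(OCc4ccccc4)cc3)c3c1O[C@H](c1ccc(OCc4ccc(OCc5ccccc5)cc4)cc1)[C@@H](OCc1ccccc1)C3)O[C@H]2c1ccc(OCc2ccccc2)cc1 | intermediate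
17 | (2S,2'R,3'S,8'S)-3',4,5',6-tetrahydroxy-2',8'-bis(4-hydroxyphenyl)-3',4'-dihydro-2'H,8'H-spiro[benzofuran-2,9'-furo[2,3-h]chromen]-3-one (CNP0228515.1) | O=C1c2c(O)cc(O)cc2O[C@]12c1c(cc(O)c3c1O[C@H](c1ccc(O)cc1)[C@@H](O)C3)O[C@H]2c1ccc(O)cc1 | target

Total step count: 7. Longest linear sequence: 6 steps (steps 1, 2, 3, 5, 6, 7); step 4 is a one-step side branch.

Steps most likely to fail

Step 6 (Proposed new method). The cation may be trapped or decompose before the hydride shift, the BOB ethers may be lost by acidolysis, or the chiral anion may give poor facial control at the spiro carbon. The fallback uses known photochemistry, sets out from 13 and returns at 16. Acetylation (Ac2O, Et3N, DMAP, CH2Cl2) of the phenol of the open-chain tautomer traps it as the aryl acetate 1,2-diketone F1. Irradiation (blue LED, benzene, rt) should bring about a Norrish–Yang photocyclisation: the carbonyl next to the flavan ring abstracts a δ-hydrogen from the same O7 methylene and the 1,5-biradical closes the C9–C8 bond to give the tertiary alcohol F2, with aryl and hydroxyl cis as expected for ortho-benzyloxyaryl ketones. No catalyst controls the absolute sense here, so the (8S,9S) isomer would have to be separated from its (8R,9R) counterpart and from products of abstraction at the benzyloxy group ortho to the other carbonyl. Methanolysis (K2CO3, MeOH, 0 °C) frees the phenol F3. Pyridinium p-toluenesulfonate in CH2Cl2 then ionises the tertiary benzylic alcohol and the phenol closes the benzofuranone ring to give 16; under these equilibrating conditions the isomer with the 8'-aryl group anti to the carbonyl is the one expected.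

Step 5. The aryllithium may attack the ketone carbonyl of the dione instead of the lactone carbonyl, or add twice after ring opening. The fallback replaces lactone opening by acylation of an open-chain amide; it sets out from 11 and 7 and returns at 13. N,O-Dimethylhydroxylamine opens dione 11 at the lactone carbonyl to the 2-hydroxyaryl α-keto N-methoxy-N-methylamide F4, and t-BuMe2SiCl with imidazole gives the silyl ether F5. Aryllithium 12 (from 7, n-BuLi, THF, −78 °C) is acylated at the amide carbonyl, whose chelated adduct cannot add a second time, to give the open-chain 1,2-diketone silyl ether F6. Bu4NF buffered with AcOH releases the phenol, which closes to hemiketal 13.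

Step 7. Hydrogenolysis may go too far and cleave the benzylic C–O bonds of the dihydrofuran or pyran ring, or stall at partly protected material. The fallback replaces reduction by Lewis-acid debenzylation with a cation scavenger; it sets out from 16, returns at 17 and makes no new compound (F0). BCl3 with pentamethylbenzene in CH2Cl2 at −78 °C should remove all benzyl and BOB groups, the benzylic cations being captured by the arene.

Further compounds

F1 | step 6 | 1-[2-acetoxy-4,6-bis(benzyloxy)phenyl]-2-[(2R,3S)-3-(benzyloxy)-5,7-bis{[4-(benzyloxy)benzyl]oxy}-2-(4-{[4-(benzyloxy)benzyl]oxy}phenyl)chroman-8-yl]ethane-1,2-dione | CC(=O)Oc1cc(OCc2ccccc2)cc(OCc2ccccc2)c1C(=O)C(=O)c1c(cc(OCc2ccc(OCc3ccccc3)cc2)c2c1O[C@H](c1ccc(OCc3ccc(OCc4ccccc4)cc3)cc1)[C@@H](OCc1ccccc1)C2)OCc1ccc(OCc2ccccc2)cc1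
F2 | step 6 | [2-acetoxy-4,6-bis(benzyloxy)phenyl][(2R,3S,8S,9S)-3-(benzyloxy)-8-[4-(benzyloxy)phenyl]-5-{[4-(benzyloxy)benzyl]oxy}-2-(4-{[4-(benzyloxy)benzyl]oxy}phenyl)-9-hydroxy-3,4,8,9-tetrahydro-2H-furo[2,3-h]chromen-9-yl]methanone | O[C@@]1(C(=O)c2c(OC(C)=O)cc(OCc3ccccc3)cc2OCc2ccccc2)c2c(cc(OCc3ccc(OCc4ccccc4)cc3)c3c2O[C@H](c2ccc(OCc4ccc(OCc5ccccc5)cc4)cc2)[C@@H](OCc2ccccc2)C3)O[C@H]1c1ccc(OCc2ccccc2)cc1
F3 | step 6 | [2,4-bis(benzyloxy)-6-hydroxyphenyl][(2R,3S,8S,9S)-3-(benzyloxy)-8-[4-(benzyloxy)phenyl]-5-{[4-(benzyloxy)benzyl]oxy}-2-(4-{[4-(benzyloxy)benzyl]oxy}phenyl)-9-hydroxy-3,4,8,9-tetrahydro-2H-furo[2,3-h]chromen-9-yl]methanone | O[C@@]1(C(=O)c2c(O)cc(OCc3ccccc3)cc2OCc2ccccc2)c2c(cc(OCc3ccc(OCc4ccccc4)cc3)c3c2O[C@H](c2ccc(OCc4ccc(OCc5ccccc5)cc4)cc2)[C@@H](OCc2ccccc2)C3)O[C@H]1c1ccc(OCc2ccccc2)cc1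
F4 | step 5 | 2-[2,4-bis(benzyloxy)-6-hydroxyphenyl]-N-methoxy-N-methyl-2-oxoacetamide | CON(C)C(=O)C(=O)c1c(O)cc(OCc2ccccc2)cc1OCc1ccccc1
F5 | step 5 | 2-[2,4-bis(benzyloxy)-6-(tert-butyldimethylsilyloxy)phenyl]-N-methoxy-N-methyl-2-oxoacetamide | CON(C)C(=O)C(=O)c1c(O[Si](C)(C)C(C)(C)C)cc(OCc2ccccc2)cc1OCc1ccccc1
F6 | step 5 | 1-[2,4-bis(benzyloxy)-6-(tert-butyldimethylsilyloxy)phenyl]-2-[(2R,3S)-3-(benzyloxy)-5,7-bis{[4-(benzyloxy)benzyl]oxy}-2-(4-{[4-(benzyloxy)benzyl]oxy}phenyl)chroman-8-yl]ethane-1,2-dione | O=C(C(=O)c1c(O[Si](C)(C)C(C)(C)C)cc(OCc2ccccc2)cc1OCc1ccccc1)c1c(cc(OCc2ccc(OCc3ccccc3)cc2)c2c1O[C@H](c1ccc(OCc3ccc(OCc4ccccc4)cc3)cc1)[C@@H](OCc1ccccc1)C2)OCc1ccc(OCc2ccccc2)cc1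
F0 | step 7 | none | none
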